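The constants hold one thing nearly fixed, and it should be frozen before anything is integrated.

substrate 0.050 M; reagent in the second phase 0.100 M; time 6.0 d; volume of the second phase over the first 0.25

1. the target and crystals together standing at 6.0 d, as a percentage of the substrate charged
2. the change that raises the amount of target and crystals together at 6.0 d, in percent of the substrate charged most ("none" if none brings more than 2 percentage points) (south / east / west / north-east / none)
3. amount of target and crystals together at 6.0 d, in percent of the substrate charged, after west

- what is said of target includes crystals
- in the second phase: reagent in the second phase; everything else is in the first
- charges count per volume of the first phase; a concentration in a rate is the amount of a species over the volume of its own phase; every rate counts per litre of the first phase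
- crystals is a solid; its amount is given per volume of the solution
- run time (flask): 6.0 d

- south: doubling the amount of reagent in the second phase, all else as stated
- east: doubling the transfer coefficient of step 3, all else as stated
- west: doubling the solubility in step 4, all else as stated
- north-east: doubling the dissolution coefficient of step 4, all else as stated

    substrate + reagent in the reaction phase → target (k1 = 0.013 /M/min)
    reagent in the reaction phase → decomposed reagent (k2 = 3.8 × 10⁻⁴ /min)
    reagent in the reaction phase ⇌ reagent in the second phase, rate k3*([reagent in the reaction phase] - [reagent in the second phase]/K3) per volume of the first phase (K3 = 1.6, k3 = 5.8 × 10⁻⁴ /min)
    crystals ⇌ target, rate k4*(cs4 - [target]) while solid is left; crystals form when [target] > cs4 (cs4 = 36 mM, k4 = 0.0051 /min)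
    target → over-reaction product (k5 = 1.6 × 10⁻⁴ /min)

What goes on in this flask? Reagent leaks from the second phase into the reaction phase, where it either meets substrate to give target or decomposes. Target goes on to over-reaction product, and it crystallises above its solubility.

What is frozen? The selectivity factor S = k₁/k₂, here 34.2 /M, because both uses of reagent are first order in it, however its level wanders.

How much substrate is converted? Suppose the reagent is used up by those two steps. The fraction f of substrate left then obeys f = exp(−S(charged reagent − charged substrate + f × charged substrate)). Starting with no substrate left gives 18.1%; putting that back gives 13.3%, then 14.4%. So the converted share is X = 85.6%.

But when? Two lags stand in series: the leak time 690 min and the reagent's starting lifetime 971 min. Their sum is the birth time τ, the moment at which the target may be imagined born in one lump: 1.15 d. It ignores back-transfer and falling substrate, so it is rough.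

And the answer? Target decays with half-life 3.01 d, so y = X exp(−k₅(t − τ)) = 28.0%.

Crystals? The lump as born, 85.6%, lies above the solubility's 72.0% of the charge, so the lump picture cannot answer this. But the target is born spread out and decays meanwhile. If I let it be born first order with time constant τ, my estimate has dissolved target peaking near 2.08 d at about 53.0%, less than the solubility's share. So I expect none, and west and north-east change nothing.

South? X rises to 99.4%, but birth comes earlier. Cutting the lifetime lag by a factor 2 gives 2.1 percentage points, against a margin of 2 points and too rough to clear it. East cuts the leak time by that factor and gives −1.5 points. I write none.

The forecast gave 30% (26% to 34%), 30% after west and south as best, where I say none, and held that “faster transfer mainly brings formation forward and exposes the target to over-reaction for longer”.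

The simulation gives 29.4%, 29.4% after west and none as best, with south at 1.3 points and east at −1.1 points. The solubility of target makes no difference to the answer here.

In the flask at 6.00 d, dissolved target is being made at 0.141 of the rate at which it is used up. By 3.00 d the passage of reagent out of the second phase already has 95% of its turnover to the asked time behind it. For the neighbour flask read at 10 d, X and τ give 11.1%. The simulation gives 12.6%.

All constants stand for no real mixture.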